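## Retrosynthetic overview

1. Target ⇒ cut the ester C3–O–C(=O) bond: 4'-O-methylepigallocatechin plus an unprotected feruloyl donor (N-feruloylbenzotriazole), joined without protecting groups by a new azolide-shuttled acylation (key C–O bond).
2. 4'-O-Methylepigallocatechin ⇒ cut the O4'–CH3 bond: site-selective mono-O-methylation of (−)-epigallocatechin.
3. (−)-Epigallocatechin ⇒ enzymatic degalloylation of (−)-epigallocatechin gallate; the feruloyl donor ⇒ ferulic acid.
4. No ring is built: rings A, B and C and both stereocentres (2R,3R) come intact from the tea catechin; methylation precedes acylation because the 4'-OMe group removes the oxidation-prone pyrogallol and blocks C2 epimerisation.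

Assumption: bulk (−)-epigallocatechin gallate (green-tea extract grade) and ferulic acid count as cheap commercial starting materials, so the flavan core with its (2R,3R) configuration is bought, not built.

## Route

Step 1
Reactants: 1 (−)-epigallocatechin 3-O-gallate, (2R,3R)
Product: 2 (−)-epigallocatechin, (2R,3R)-2-(3,4,5-trihydroxyphenyl)chromane-3,5,7-triol
Conditions: tannase (tannin acyl hydrolase, EC 3.1.1.20, Aspergillus oryzae), 50 mM citrate buffer pH 5.0, N2, 35 °C, 3 h; EtOAc extraction, pH 6.5 phosphate wash to remove gallic acid
Reagents that add atoms: none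
Why: Enzymatic ester hydrolysis cleaves only the galloyl ester at pH 5, where the flavan neither epimerises at C2 nor autoxidises, so both stereocentres are carried over unchanged.

Step 2
Reactants: 2 (−)-epigallocatechin
Product: 3 4'-O-methyl-(−)-epigallocatechin, (2R,3R)-2-(3,5-dihydroxy-4-methoxyphenyl)chromane-3,5,7-triol
Conditions: MeI (1.05 equiv), KHCO3 (1.0 equiv), degassed DMF, Ar, dark, 20 °C, 16 h; AcOH quench; C18 reversed-phase chromatography
Reagents that add atoms: iodomethane, CI
Why: Base-limited Williamson O-methylation: one equivalent of weak base ionises mainly the most acidic hydroxyl, the 4'-OH of ring B (its phenoxide is held by two flanking O–H hydrogen bonds and is roughly 1–1.5 pKa units more acidic than the ring A phenols), as in the 4-O-selective alkylation of gallate esters; the methylated ring B is no longer unusually acidic, so over-alkylation stops, and 20 °C avoids quinone-methide epimerisation at C2.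

Step 3
Reactants: 4 (E)-ferulic acid
Product: 5 N-feruloylbenzotriazole, (E)-1-(1H-benzotriazol-1-yl)-3-(4-hydroxy-3-methoxyphenyl)prop-2-en-1-one
Conditions: 1H-benzotriazole (4.0 equiv), SOCl2 (1.05 equiv), THF–CH2Cl2, 0 → 20 °C, 3 h; filter benzotriazole hydrochloride, aqueous wash, crystallise
Reagents that add atoms: 1H-benzotriazole, c1ccc2[nH]nnc2c1
Why: Carboxyl activation as an N-acylbenzotriazole (thionyl chloride/benzotriazole method), which tolerates a free phenol because the sulfinyl-benzotriazole reagent reacts with the carboxylic acid far faster than with a neutral phenol; the E alkene is untouched.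

Step 4
Reactants: 3 4'-O-methyl-(−)-epigallocatechin; 5 N-feruloylbenzotriazole
Product: 7 4'-O-methylepigallocatechin-3-O-ferulate (target), via 7-O-feruloyl aryl ester 6 (not isolated)
Conditions: 5 (1.3 equiv, added over 6 h), DBU (1,8-diazabicyclo[5.4.0]undec-7-ene, 0.3 equiv), 1H-benzotriazole (0.3 equiv), 4 Å molecular sieves, degassed DMF–MeCN 1:1, Ar, dark, 40 °C, 24 h; then MeOH, 0 °C, 30 min; AcOH; C18 chromatography
Reagents that add atoms: none
Why: Proposed new method: azolide-shuttled, thermodynamically funnelled O-acylation of an unprotected polyphenolic alcohol — benzotriazolide (from DBU and benzotriazole) makes acylation of the four phenols of ring A and ring B (and of the ferulate's own phenol) reversible, because aryl ferulates such as 6 are active esters that benzotriazolide re-cleaves to 5 by the microscopic reverse of their formation (benzotriazole pKa about 8 against about 9.5 for the phenols), whereas DBU-catalysed acylation of the single aliphatic OH at C3 gives an alkyl ester several kcal/mol more stable and inert to azolide, so the acyl flux drains to O3 and the methanol quench strips any residual phenolic ester; the C3–O bond is never broken and the 4'-OMe group blocks quinone-methide epimerisation at C2, so (2R,3R) is retained; closest known reaction type: 1,2,4-triazolide/DBU-catalysed transesterification from aryl or enol esters and base-mediated O-acylation with N-acylbenzotriazoles, together with the selective cleavage of aryl over alkyl esters by N-nucleophiles.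

## Compound list

1 | (−)-epigallocatechin 3-O-gallate, (2R,3R) | O=C(O[C@@H]1Cc2c(O)cc(O)cc2O[C@@H]1c1cc(O)c(O)c(O)c1)c1cc(O)c(O)c(O)c1 | starting material
2 | (−)-epigallocatechin, (2R,3R) | O[C@@H]1Cc2c(O)cc(O)cc2O[C@@H]1c1cc(O)c(O)c(O)c1 | intermediate
3 | 4'-O-methyl-(−)-epigallocatechin, (2R,3R) | O[C@@H]1Cc2c(O)cc(O)cc2O[C@@H]1c1cc(O)c(OC)c(O)c1 | intermediate
4 | (E)-ferulic acid | COc1cc(/C=C/C(=O)O)ccc1O | starting material
5 | N-feruloylbenzotriazole, (E) | COc1cc(/C=C/C(=O)n2nnc3ccccc32)ccc1O | intermediate
6 | 7-O-feruloyl-4'-O-methylepigallocatechin, (2R,3R), representative of the transient phenolic esters | O[C@@H]1Cc2c(O)cc(OC(=O)/C=C/c3ccc(O)c(OC)c3)cc2O[C@@H]1c1cc(O)c(OC)c(O)c1 | intermediate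
7 | 4'-O-methylepigallocatechin-3-O-ferulate, (2R,3R), E | COc1cc(/C=C/C(=O)O[C@@H]2Cc3c(O)cc(O)cc3O[C@@H]2c2cc(O)c(OC)c(O)c2)ccc1O | target

## Step count and risk

Total steps: 4. Longest linear sequence: 3 (1 → 2 → 3 → 7); step 3 is a one-step side branch.

Most likely to fail, first: step 4 (the proposed new method). The hindered axial 3-OH may acylate too slowly, or ferulate self-esters may precipitate before the acyl pool has drained to O3. The fallback is known chemistry; it sets out from 3 and 4 and comes back to the route at 7. TBSCl (4.4 equiv) and imidazole in DMF silylate only the four phenols of 3 and give 5,7,3',5'-tetra-O-TBS-4'-O-methylepigallocatechin F1 with the 3-OH free. Ferulic acid 4 with TBSCl (2.2 equiv) and imidazole gives tert-butyldimethylsilyl 4-O-TBS-ferulate F2, whose silyl ester is cleaved by K2CO3 in MeOH–THF–H2O to 4-O-TBS-ferulic acid F3. Steglich coupling of F1 with F3 (EDC·HCl, DMAP, CH2Cl2) gives the pentasilyl 3-O-ester F4, and Et3N·3HF in THF removes all five silyl groups to give 7.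

Second: step 2. The methylation may give a mixture of 4'-, 3'- and ring A methyl ethers, and the ring B anion is air-sensitive. The fallback sets out from 2 and comes back at 3. It replaces the chemical alkylation by enzymatic methyl transfer: recombinant catechol O-methyltransferase (EC 2.1.1.6), S-adenosyl-L-methionine, MgCl2, ascorbate, pH 7.5 phosphate buffer, 37 °C under N2. The enzyme binds only the vicinal-diol ring B through magnesium and methylates O4', the established metabolic regiochemistry for this substrate; it makes no new compound (F0).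

Third: step 3. The free phenol of 4 may be chlorosulfinylated or self-esterified, lowering yield and purity of 5. The fallback sets out from 4 and comes back at 5. DCC and N-hydroxysuccinimide in THF convert 4 into ferulic acid N-succinimidyl ester F5 (carbodiimide active-ester formation, tolerant of free phenols). Added to benzotriazole/DBU at the start of step 4, F5 is transacylated in the flask to 5.

## Further compounds

F1 | step 4 | 5,7,3',5'-tetra-O-TBS-4'-O-methylepigallocatechin, (2R,3R) | O[C@@H]1Cc2c(O[Si](C)(C)C(C)(C)C)cc(O[Si](C)(C)C(C)(C)C)cc2O[C@@H]1c1cc(O[Si](C)(C)C(C)(C)C)c(OC)c(O[Si](C)(C)C(C)(C)C)c1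
F2 | step 4 | tert-butyldimethylsilyl (E)-4-O-TBS-ferulate | COc1cc(/C=C/C(=O)O[Si](C)(C)C(C)(C)C)ccc1O[Si](C)(C)C(C)(C)C
F3 | step 4 | (E)-4-O-TBS-ferulic acid | COc1cc(/C=C/C(=O)O)ccc1O[Si](C)(C)C(C)(C)C
F4 | step 4 | 5,7,3',5'-tetra-O-TBS-4'-O-methylepigallocatechin 3-O-(4-O-TBS-ferulate), (2R,3R), E | COc1cc(/C=C/C(=O)O[C@@H]2Cc3c(O[Si](C)(C)C(C)(C)C)cc(O[Si](C)(C)C(C)(C)C)cc3O[C@@H]2c2cc(O[Si](C)(C)C(C)(C)C)c(OC)c(O[Si](C)(C)C(C)(C)C)c2)ccc1O[Si](C)(C)C(C)(C)C
F0 | step 2 | none | none
F5 | step 3 | (E)-ferulic acid N-succinimidyl ester | COc1cc(/C=C/C(=O)ON2C(=O)CCC2=O)ccc1O
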